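All runs were generated by integration from invented constants, noise included.

Birch grows slower as it runs, and we ask how much of that slowness goes beyond the using up of substrate and partner.

| flask | substrate | partner | free catalyst | time |
|---|---|---|---|---|
| birch | 0.600 M | 0.660 M | 0.00300 M |  |
| cedar | 0.600 M | 0.660 M | 0.00600 M |  |
| alder | 1.20 M | 0.660 M | 0.00300 M |  |
| larch | 0.600 M | 0.660 M | 0.00300 M | 40 min |

- birch run (time / min: [target] / M): 4.0: 0.2214; 8.0: 0.3183; 12: 0.3694; 16: 0.4065; 20: 0.4310
- cedar run (time / min: [target] / M): 4.0: 0.3221; 8.0: 0.4152; 12: 0.4622; 16: 0.4899; 20: 0.5062
- alder run (time / min: [target] / M): 4.0: 0.3615; 8.0: 0.4721; 12: 0.5237; 16: 0.5584; 20: 0.5818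

(readings scatter by 0.002 M)

- Overall: substrate + partner -> target, with free catalyst as catalyst.
- Constant volume, constant temperature.
- The analysis sees a species whether free or bound.
- "The second partner" is partner.
- An order is taken over about fifteen percent of the charge, up and down.

* reaction order in [free catalyst] at the outset, round the charge of the birch run, defined at two percent of the substrate turned into target
* reaction order in [substrate] at the outset, round the charge of the birch run, defined at two percent of the substrate turned into target (one fixed amount of target, the same in the runs compared)
* target in the larch run at 40 min, as a share of the substrate charged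

We turn each reading into a count G. It is the logarithm of partner left over substrate left, taken against that ratio at the start and divided by the difference of the two charges. If the rate is a constant times substrate times partner (second-order), G climbs in a straight line with time, and its slope is that constant.

Take the birch column at 4.0 min, 12 min and 20 min. G reads 0.863 M⁻¹, 2.27 M⁻¹ and 3.48 M⁻¹. The later span of 8.0 min gains 1.21 M⁻¹, less than the 1.40 M⁻¹ of the earlier one, so the line bends. In birch the later gain over the earlier gain reads 0.862 per span. We call this ratio the fade f.

Now the first row, read across. Cedar's G is 1.93 times birch's, which we read as a catalyst order of 0.952. Alder's G is 0.933 times birch's, and G already counts substrate once, so we read a substrate order of 0.900. Both are means over the first readings, not values at the outset.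

Larch has birch's charge, so we iterate: each new span gains f times the last. Two full spans and half of a further one carry G from 20 min to 40 min, reaching 5.80 M⁻¹. Undoing the count gives 0.493 M of target, or 82.1% of the substrate charged.

The forecast gives a catalyst order of 0.95 (0.82 to 1.05), a substrate order of 0.85 (0.6 to 1.05) and a larch share of 82% (78.5% to 85.5%). On substrate it says “so substrate order is a little below one”. Our substrate order stands above its value.

The flask gives a catalyst order of 1.0, a substrate order of 1.0 and a larch share of 83.3%. At equal target made, alder runs 2.0 times as fast as birch.

    free catalyst + partner ⇌ catalyst-reagent complex, settled at all times (11.20 M⁻¹)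
    catalyst-reagent complex + substrate → target + free catalyst (62.40 M⁻¹ min⁻¹)
    free catalyst + substrate → spent catalyst + substrate (0.4572 M⁻¹ min⁻¹)
    free catalyst + target ⇌ catalyst-product complex, settled at all times (17.20 M⁻¹)

Run backward, f serves as well. Moving birch's first mean slope back a quarter of a span gives a starting constant of 0.224 M⁻¹ min⁻¹ in the units of G per minute. A quarter of the substrate turned means a G of 0.498 M⁻¹, so birch should get there in 2.22 min, and it took 2.17 min. Scaled to cedar's catalyst charge, the same constant gives 1.11 min, and cedar took 1.07 min.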